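At 6.00 min you read 22.6% of E in the blue run, and at 12.0 min you read 49.4%; at that later time teal, with half the D, reads 51.5%.

| flask | D | Q | Z | remark | time |
|---|---|---|---|---|---|
| blue | 36 mM | 54 mM | 1.5 mM (held) | run made earlier |  |
| grey | 36 mM | 36 mM | 1.5 mM (held) | run made earlier |  |
| amber | 36 mM | 81 mM | 1.5 mM (held) | run made earlier |  |
| teal | 18 mM | 54 mM | 1.5 mM (held) | run made earlier |  |
| Sunday's | 36 mM | 54.0 mM (in portions, 2, over 8.0 min) | 1.5 mM (held) | first portion at the start, last at 8.0 min | 12 min |
| Saturday's | 36 mM | 54.0 mM (fed, over 8.0 min) | 1.5 mM (held) | all else is in the flask from the start; the feed brings no volume worth counting | 12 min |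
| Tuesday's | 36 mM (fed, over 8.0 min) | 54.0 mM | 1.5 mM (held) | all else is in the flask from the start; the feed brings no volume worth counting | 12 min |
| Friday's | 36 mM | 54.0 mM | 1.5 mM (held) | everything together at the start | 12 min |

| run | time / min | E / % |
|---|---|---|
| blue | 0.833 | 2.0 |
| blue | 2.50 | 4.5 |
| blue | 4.00 | 10.0 |
| blue | 6.00 | 22.6 |
| blue | 10.0 | 39.3 |
| blue | 12.0 | 49.4 |
| grey | 2.00 | 2.6 |
| grey | 4.00 | 6.9 |
| grey | 6.00 | 14.3 |
| grey | 8.00 | 22.6 |
| grey | 10.0 | 28.7 |
| grey | 12.0 | 34.6 |
| amber | 0.833 | 0.4 |
| amber | 2.50 | 6.1 |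
| amber | 4.00 | 14.8 |
| amber | 6.00 | 29.7 |
| amber | 10.0 | 53.2 |
| amber | 12.0 | 63.2 |
| teal | 1.00 | 0.1 |
| teal | 2.00 | 2.6 |
| teal | 3.00 | 6.5 |
| teal | 6.00 | 23.4 |
| teal | 12.0 | 51.5 |

(readings scatter by 1 percentage point)

- at the start none of J is dissolved
- steps under discussion: D + J -> X; J + Q -> G; X + G -> E; Z <-> J

- which flask leads in amount of E, in percent of the D charged ("all alike" within 1.5 percentage points) (Sunday's / Saturday's / Tuesday's / Friday's / all alike)
- how much E is there at the end, in percent of the D charged: Sunday's
- how much E is there at the end, in percent of the D charged: Saturday's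
- how much E is there at the end, in percent of the D charged: Tuesday's
- how much E is there at the end, in percent of the D charged: Friday's

My reckoning treats X + G → E as pseudo-first-order in X. I assume that between those two blue readings D stands as X and Q as G, so cG is about the charge less the mean E, 41.0 mM. The two readings then give 9.78 min as the half-life of X at that cG, and I let it shorten in proportion to cG.

Blue's last reading equals 9.62 min of reaction at that cG. In Saturday's and Sunday's the Q arrives on average 4.00 min late, which leaves 5.62 min and about 32.8% of E in each. Friday's repeats blue, and I put Tuesday's, with its Q in from the start, between these.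

The forecast gave 37% for Sunday's, 41% for Saturday's, 40% for Tuesday's and 49.5% for Friday's, so Friday's leads, reckoned by “Integrating Q over time after the lag”. We differ on Sunday's and Saturday's, where my 32.8% stands lower than both of its numbers.

The flasks give 34.3%, 35.9%, 39.1% and 48.6% in that order, so Friday's leads.

    D + J → X (k = 9.75 M⁻¹ s⁻¹)
    J + Q → G (k = 4.58 M⁻¹ s⁻¹)
    X + G → E (k = 0.0305 M⁻¹ s⁻¹)
    Z ⇌ J, rate k4*(csat - [J]) (kL = 0.901 s⁻¹)

Saturday's result equals 0.642 of the half-lives I read from blue, against 0.575 reckoned. At 6.00 min, Saturday's holds a cG of 21.4 mM and Friday's 39.2 mM. Now take Sunday's with 220 mM of Q instead of 54.0 mM. Scaling cG with the charge shortens the half-life to 2.40 min, so the same 5.62 min gives 80.2% of E, and that neighbouring flask gives 80.9%.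

The data are simulated with constants of no real substance; scatter was added.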